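The pentamer (rings A–E, lettered from the 2,4,6-trihydroxyphenoxy end) is cut at the B–C ether. In ring B the C4 hydroxyl sits between the oxygens on C3 and C5 and opposite the oxygen on C1. A formyl group placed on C4 therefore activates C3 and C5 for addition–elimination and is afterwards oxidised to that hydroxyl. In one flask the C–D–E phenol and then methoxide replace the two fluorides of 4-(benzyloxy)-2,6-difluorobenzaldehyde, forming the C5–O(ring C) and C3–O bonds. The same aldehyde-to-phenol device builds the C–D–E phenol from two bromobenzaldehydes. Ring A is added by Ullmann coupling and thirteen methyl ethers are cleaved last.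

Key step: step 6

Remark on the chemistry: the target is achiral (no stereocentre, freely rotating diaryl ether axes), so no stereodescriptors appear. Each ring is numbered from the carbon whose ether oxygen points towards ring A.

Step 1
Reactants: 1 3,4,5-trimethoxyphenol; 2 4-bromo-3,5-dimethoxybenzaldehyde
Product: 3 3,5-dimethoxy-4-(3,4,5-trimethoxyphenoxy)benzaldehyde
Conditions: CuI (10 mol%), N,N-dimethylglycine·HCl (30 mol%), Cs2CO3 (2 equiv), 1,4-dioxane, 100 °C, argon
Reagents that add atoms: none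
Why: Ullmann-type diaryl ether synthesis under monovalent copper catalysis, electronically matched because the C–Br bond of 2 is activated by the para formyl group and 1 is an unhindered, electron-rich phenoxide, while the non-enolisable aldehyde tolerates carbonate base.

Step 2
Reactants: 3 3,5-dimethoxy-4-(3,4,5-trimethoxyphenoxy)benzaldehyde
Product: 5 3,5-dimethoxy-4-(3,4,5-trimethoxyphenoxy)phenol, via aryl formate 4 (not isolated)
Conditions: mCPBA (1.3 equiv), CH2Cl2, 0 °C to rt; crude formate, K2CO3 (cat.), MeOH, argon, rt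
Reagents that add atoms: mCPBA (3-chloroperoxybenzoic acid), O=C(OO)c1cccc(Cl)c1
Why: Baeyer–Villiger oxidation in which the aryl group, enriched by the para aryloxy oxygen, migrates from the Criegee adduct in preference to hydride, and the formate is then removed by base-catalysed transesterification, the sequence that also turns 3,4,5-trimethoxybenzaldehyde into 3,4,5-trimethoxyphenol.

Step 3
Reactants: 5 3,5-dimethoxy-4-(3,4,5-trimethoxyphenoxy)phenol; 6 2-bromo-3,4,5-trimethoxybenzaldehyde
Product: 7 2-[3,5-dimethoxy-4-(3,4,5-trimethoxyphenoxy)phenoxy]-3,4,5-trimethoxybenzaldehyde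
Conditions: CuI (10 mol%), N,N-dimethylglycine·HCl (30 mol%), Cs2CO3 (2 equiv), 1,4-dioxane, 100 °C, argon
Reagents that add atoms: none
Why: Ullmann-type diaryl ether synthesis in which the ortho formyl group of 6 polarises the C–Br bond and can guide copper to it, and phenol 5 has both ortho positions free, ortho-halobenzaldehydes and ortho-halobenzoates being a long-established substrate class for this coupling.

Step 4
Reactants: 7 2-[3,5-dimethoxy-4-(3,4,5-trimethoxyphenoxy)phenoxy]-3,4,5-trimethoxybenzaldehyde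
Product: 9 2-[3,5-dimethoxy-4-(3,4,5-trimethoxyphenoxy)phenoxy]-3,4,5-trimethoxyphenol, via aryl formate 8 (not isolated)
Conditions: mCPBA (1.3 equiv), CH2Cl2, 0 °C to rt; crude formate, K2CO3 (cat.), MeOH, argon, rt
Reagents that add atoms: mCPBA (3-chloroperoxybenzoic acid), O=C(OO)c1cccc(Cl)c1
Why: Baeyer–Villiger oxidation favoured by the ortho aryloxy and para methoxy donors of ring C, followed by transesterification of the formate, which places the free hydroxyl exactly on C1 of ring C without any protecting group; ring D is too electron-rich for a Smiles migration of the resulting phenoxide.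

Step 5
Reactants: 10 2,6-difluoro-4-hydroxybenzaldehyde
Product: 11 4-(benzyloxy)-2,6-difluorobenzaldehyde
Conditions: BnBr (1.1 equiv), K2CO3 (1.5 equiv), DMF, rt
Reagents that add atoms: benzyl bromide, BrCc1ccccc1
Why: Williamson ether synthesis, in which the weakly nucleophilic para-formyl phenoxide is alkylated by the reactive benzylic bromide at room temperature much faster than it can attack a C–F carbon of a second molecule.

Step 6
Reactants: 9 2-[3,5-dimethoxy-4-(3,4,5-trimethoxyphenoxy)phenoxy]-3,4,5-trimethoxyphenol; 11 4-(benzyloxy)-2,6-difluorobenzaldehyde; 12 sodium methoxide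
Product: 14 4-(benzyloxy)-2-methoxy-6-{2-[3,5-dimethoxy-4-(3,4,5-trimethoxyphenoxy)phenoxy]-3,4,5-trimethoxyphenoxy}benzaldehyde, via monofluoride 13 (not isolated)
Conditions: 9 (1.0 equiv), 11 (1.1 equiv), Cs2CO3 (1.2 equiv), DMSO, 70 °C; then 12 (25 wt% in MeOH, 3 equiv), 55 °C, same flask
Reagents that add atoms: sodium methoxide 12, C[O-].[Na+]
Why: Both substitutions are SNAr addition–eliminations in which the oxygen nucleophile adds to a C–F carbon ortho to the formyl group, the carbonyl oxygen takes up the charge of the Meisenheimer adduct, and fluoride departs. The closest known chemistry is the stepwise replacement of the fluorides of 2,6-difluorobenzaldehydes by phenoxides and alkoxides. No ring is closed and no stereocentre is formed. The step needs mono-aryloxylation, which is secured because the two C–F sites of 11 are equivalent by symmetry, 9 is the limiting partner, and the aryloxy group in 13 both donates into ring B and crowds the remaining C–F carbon, so a second bulky phenoxide reacts far more slowly. Methoxide, small and much more nucleophilic, is held back until 9 is consumed and then attacks the fluorine-bearing carbon of 13 rather than the C–OAr or C–OBn carbons, since addition is fastest at C–F and aryloxide or benzyloxide are poorer leaving groups in this manifold. Addition of methoxide to the aldehyde is reversible and only lowers the concentration of reactive substrate, and DMSO avoids the amine release that amide solvents show with alkoxides.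

Step 7
Reactants: 14 4-(benzyloxy)-2-methoxy-6-{2-[3,5-dimethoxy-4-(3,4,5-trimethoxyphenoxy)phenoxy]-3,4,5-trimethoxyphenoxy}benzaldehyde
Product: 16 4-(benzyloxy)-2-methoxy-6-{2-[3,5-dimethoxy-4-(3,4,5-trimethoxyphenoxy)phenoxy]-3,4,5-trimethoxyphenoxy}phenol, via aryl formate 15 (not isolated)
Conditions: mCPBA (1.2 equiv), CH2Cl2, 0 °C to rt; crude formate, K2CO3 (cat.), degassed MeOH, argon, rt
Reagents that add atoms: mCPBA (3-chloroperoxybenzoic acid), O=C(OO)c1cccc(Cl)c1
Why: Baeyer–Villiger oxidation of a 2,4,6-trioxygenated benzaldehyde, whose aryl group migrates very readily, so the activating carbon leaves as formate and the C4 oxygen of ring B stands where it was; benzyl, methyl and diaryl ethers are inert to the peracid, and exclusion of air protects the electron-rich phenol.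

Step 8
Reactants: 16 4-(benzyloxy)-2-methoxy-6-{2-[3,5-dimethoxy-4-(3,4,5-trimethoxyphenoxy)phenoxy]-3,4,5-trimethoxyphenoxy}phenol
Product: 17 5-(benzyloxy)-1,2-dimethoxy-3-{2-[3,5-dimethoxy-4-(3,4,5-trimethoxyphenoxy)phenoxy]-3,4,5-trimethoxyphenoxy}benzene
Conditions: MeI (1.5 equiv), K2CO3 (2 equiv), DMF, rt
Reagents that add atoms: iodomethane, CI
Why: Williamson O-methylation of the only free hydroxyl with a small electrophile that reaches the flanked phenoxide, masking C4–OH so that only C1–OH of ring B is arylated later.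

Step 9
Reactants: 17 5-(benzyloxy)-1,2-dimethoxy-3-{2-[3,5-dimethoxy-4-(3,4,5-trimethoxyphenoxy)phenoxy]-3,4,5-trimethoxyphenoxy}benzene
Product: 18 3,4-dimethoxy-5-{2-[3,5-dimethoxy-4-(3,4,5-trimethoxyphenoxy)phenoxy]-3,4,5-trimethoxyphenoxy}phenol
Conditions: H2 (1 atm), 10% Pd/C, EtOAc–MeOH, rt
Reagents that add atoms: none
Why: Catalytic hydrogenolysis cleaves only the benzylic C–O bond, since aryl methyl ethers and diaryl ethers are untouched under these conditions.

Step 10
Reactants: 18 3,4-dimethoxy-5-{2-[3,5-dimethoxy-4-(3,4,5-trimethoxyphenoxy)phenoxy]-3,4,5-trimethoxyphenoxy}phenol; 19 2-iodo-1,3,5-trimethoxybenzene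
Product: 20 1,2-dimethoxy-3-{2-[3,5-dimethoxy-4-(3,4,5-trimethoxyphenoxy)phenoxy]-3,4,5-trimethoxyphenoxy}-5-(2,4,6-trimethoxyphenoxy)benzene (tridecamethyl ether of the target)
Conditions: 19 (1.5 equiv), CuI (20 mol%), picolinic acid (40 mol%), K3PO4 (2 equiv), DMSO, 100 °C, argon
Reagents that add atoms: none
Why: Ullmann-type diaryl ether synthesis with the CuI–picolinic acid system developed for hindered partners, in which the phenoxide of 18 has both ortho positions free and the iodide leaving group offsets the electron-rich, doubly ortho-substituted ring A.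

Step 11
Reactants: 20 tridecamethyl ether of the target
Product: 21 2-{3-[2-(3,5-dihydroxy-4-(3,4,5-trihydroxyphenoxy)phenoxy)-3,4,5-trihydroxyphenoxy]-4,5-dihydroxyphenoxy}benzene-1,3,5-triol (CNP0228612.0)
Conditions: BBr3 (about 2 equiv per OMe), CH2Cl2, −78 °C to rt, argon; then H2O, 0 °C; size-exclusion or reversed-phase purification under argon
Reagents that add atoms: none
Why: Lewis-acid ether cleavage in which BBr3 binds each methoxy oxygen and bromide attacks the methyl carbon in an SN2 step, whereas the four aryl–O–aryl linkages offer no sp3 carbon and survive, and hydrolysis of the aryl borates releases the thirteen hydroxyls.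

Compound list
1 | 3,4,5-trimethoxyphenol | COc1cc(O)cc(OC)c1OC | starting material
2 | 4-bromo-3,5-dimethoxybenzaldehyde | COc1cc(C=O)cc(OC)c1Br | starting material
3 | 3,5-dimethoxy-4-(3,4,5-trimethoxyphenoxy)benzaldehyde | O=Cc1cc(OC)c(Oc2cc(OC)c(OC)c(OC)c2)c(OC)c1 | intermediate
4 | 3,5-dimethoxy-4-(3,4,5-trimethoxyphenoxy)phenyl formate | O=COc1cc(OC)c(Oc2cc(OC)c(OC)c(OC)c2)c(OC)c1 | intermediate
5 | 3,5-dimethoxy-4-(3,4,5-trimethoxyphenoxy)phenol | Oc1cc(OC)c(Oc2cc(OC)c(OC)c(OC)c2)c(OC)c1 | intermediate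
6 | 2-bromo-3,4,5-trimethoxybenzaldehyde | O=Cc1cc(OC)c(OC)c(OC)c1Br | starting material
7 | 2-[3,5-dimethoxy-4-(3,4,5-trimethoxyphenoxy)phenoxy]-3,4,5-trimethoxybenzaldehyde | O=Cc1cc(OC)c(OC)c(OC)c1Oc1cc(OC)c(Oc2cc(OC)c(OC)c(OC)c2)c(OC)c1 | intermediate
8 | 2-[3,5-dimethoxy-4-(3,4,5-trimethoxyphenoxy)phenoxy]-3,4,5-trimethoxyphenyl formate | O=COc1cc(OC)c(OC)c(OC)c1Oc1cc(OC)c(Oc2cc(OC)c(OC)c(OC)c2)c(OC)c1 | intermediate
9 | 2-[3,5-dimethoxy-4-(3,4,5-trimethoxyphenoxy)phenoxy]-3,4,5-trimethoxyphenol | Oc1cc(OC)c(OC)c(OC)c1Oc1cc(OC)c(Oc2cc(OC)c(OC)c(OC)c2)c(OC)c1 | intermediate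
10 | 2,6-difluoro-4-hydroxybenzaldehyde | O=Cc1c(F)cc(O)cc1F | starting material
11 | 4-(benzyloxy)-2,6-difluorobenzaldehyde | O=Cc1c(F)cc(OCc2ccccc2)cc1F | intermediate
12 | sodium methoxide | C[O-].[Na+] | starting material
13 | 4-(benzyloxy)-2-fluoro-6-{2-[3,5-dimethoxy-4-(3,4,5-trimethoxyphenoxy)phenoxy]-3,4,5-trimethoxyphenoxy}benzaldehyde | O=Cc1c(F)cc(OCc2ccccc2)cc1Oc1cc(OC)c(OC)c(OC)c1Oc1cc(OC)c(Oc2cc(OC)c(OC)c(OC)c2)c(OC)c1 | intermediate
14 | 4-(benzyloxy)-2-methoxy-6-{2-[3,5-dimethoxy-4-(3,4,5-trimethoxyphenoxy)phenoxy]-3,4,5-trimethoxyphenoxy}benzaldehyde | O=Cc1c(OC)cc(OCc2ccccc2)cc1Oc1cc(OC)c(OC)c(OC)c1Oc1cc(OC)c(Oc2cc(OC)c(OC)c(OC)c2)c(OC)c1 | intermediate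
15 | 4-(benzyloxy)-2-methoxy-6-{2-[3,5-dimethoxy-4-(3,4,5-trimethoxyphenoxy)phenoxy]-3,4,5-trimethoxyphenoxy}phenyl formate | O=COc1c(OC)cc(OCc2ccccc2)cc1Oc1cc(OC)c(OC)c(OC)c1Oc1cc(OC)c(Oc2cc(OC)c(OC)c(OC)c2)c(OC)c1 | intermediate
16 | 4-(benzyloxy)-2-methoxy-6-{2-[3,5-dimethoxy-4-(3,4,5-trimethoxyphenoxy)phenoxy]-3,4,5-trimethoxyphenoxy}phenol | Oc1c(OC)cc(OCc2ccccc2)cc1Oc1cc(OC)c(OC)c(OC)c1Oc1cc(OC)c(Oc2cc(OC)c(OC)c(OC)c2)c(OC)c1 | intermediate
17 | 5-(benzyloxy)-1,2-dimethoxy-3-{2-[3,5-dimethoxy-4-(3,4,5-trimethoxyphenoxy)phenoxy]-3,4,5-trimethoxyphenoxy}benzene | COc1c(OC)cc(OCc2ccccc2)cc1Oc1cc(OC)c(OC)c(OC)c1Oc1cc(OC)c(Oc2cc(OC)c(OC)c(OC)c2)c(OC)c1 | intermediate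
18 | 3,4-dimethoxy-5-{2-[3,5-dimethoxy-4-(3,4,5-trimethoxyphenoxy)phenoxy]-3,4,5-trimethoxyphenoxy}phenol | COc1c(OC)cc(O)cc1Oc1cc(OC)c(OC)c(OC)c1Oc1cc(OC)c(Oc2cc(OC)c(OC)c(OC)c2)c(OC)c1 | intermediate
19 | 2-iodo-1,3,5-trimethoxybenzene | COc1cc(OC)c(I)c(OC)c1 | starting material
20 | 1,2-dimethoxy-3-{2-[3,5-dimethoxy-4-(3,4,5-trimethoxyphenoxy)phenoxy]-3,4,5-trimethoxyphenoxy}-5-(2,4,6-trimethoxyphenoxy)benzene | COc1cc(OC)c(Oc2cc(OC)c(OC)c(Oc3cc(OC)c(OC)c(OC)c3Oc3cc(OC)c(Oc4cc(OC)c(OC)c(OC)c4)c(OC)c3)c2)c(OC)c1 | intermediate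
21 | 2-{3-[2-(3,5-dihydroxy-4-(3,4,5-trihydroxyphenoxy)phenoxy)-3,4,5-trihydroxyphenoxy]-4,5-dihydroxyphenoxy}benzene-1,3,5-triol (CNP0228612.0) | Oc1cc(O)c(Oc2cc(O)c(O)c(Oc3cc(O)c(O)c(O)c3Oc3cc(O)c(Oc4cc(O)c(O)c(O)c4)c(O)c3)c2)c(O)c1 | target

Total step count: 11. Longest linear sequence: 10 (steps 1–4 and 6–11; step 5 is a one-step side branch).

Steps most likely to fail

**Step 6 (key step).**
- What may go wrong before methoxide is added: the first substitution may be slow because the para benzyloxy oxygen feeds electron density into ring B, and a second phenoxide may add.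
- What may go wrong afterwards: methoxide may rest on the carbonyl group as hemiacetal, trigger hydride transfer between aldehyde molecules, or exchange with the aryloxy group already installed.
- Fallback (sets out from 9, comes back at 14): the activator is changed to a nitrile. It is slimmer, is not consumed by methoxide, and lets each substitution be run and purified on its own. Commercial 2,6-difluoro-4-hydroxybenzonitrile F1 is benzylated (BnBr, K2CO3, DMF, rt) to 4-(benzyloxy)-2,6-difluorobenzonitrile F2. Phenol 9 with Cs2CO3 in DMSO at 80 °C should give the mono-aryloxy fluoronitrile F3. NaOMe in MeOH–THF at reflux should then give the methoxy nitrile F4. Reduction with iBu2AlH in toluene at −78 to 0 °C and hydrolysis of the aluminium aldimine with aqueous HCl deliver 14.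

**Step 10.**
- What may go wrong: insertion of copper into the C–I bond of the electron-rich, doubly ortho-substituted ring A may be slow. Reductive loss of iodine and oxidative wear of the valuable phenoxide could then compete.
- Fallback (sets out from 18, comes back at 21): ring A is brought in as the formyl-activated bromide 2 under the conditions of step 1, a coupling already rehearsed on the closely related phenol 1. This should give the pentameric aldehyde F5. mCPBA in CH2Cl2 converts it into the pentameric aryl formate F6, and catalytic K2CO3 in MeOH into the ring A phenol F7. That compound carries twelve methyl ethers and a free C4 hydroxyl on ring A, and it goes directly into the BBr3 conditions of step 11 to give 21.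

**Step 11.**
- What may go wrong: cleavage may stall when partly dealkylated boron aryloxides fall out of CH2Cl2. The polar, oxidation-prone product may also be lost or darkened during direct isolation.
- Fallback (sets out from 20, comes back at 21): capture and release. After BBr3 treatment and aqueous quench the crude polyphenol is not purified but peracetylated (Ac2O, pyridine, rt) to the tridecaacetate F8. This neutral, air-stable compound can be chromatographed on silica and separated from under-cleaved material, which is returned to BBr3. Acid-catalysed methanolysis (HCl generated from AcCl in MeOH, argon, rt to 40 °C) then releases 21 without exposing the pyrogallol units to base.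

Further compounds
F1 | step 6 | 2,6-difluoro-4-hydroxybenzonitrile | N#Cc1c(F)cc(O)cc1F
F2 | step 6 | 4-(benzyloxy)-2,6-difluorobenzonitrile | N#Cc1c(F)cc(OCc2ccccc2)cc1F
F3 | step 6 | 4-(benzyloxy)-2-fluoro-6-{2-[3,5-dimethoxy-4-(3,4,5-trimethoxyphenoxy)phenoxy]-3,4,5-trimethoxyphenoxy}benzonitrile | N#Cc1c(F)cc(OCc2ccccc2)cc1Oc1cc(OC)c(OC)c(OC)c1Oc1cc(OC)c(Oc2cc(OC)c(OC)c(OC)c2)c(OC)c1
F4 | step 6 | 4-(benzyloxy)-2-methoxy-6-{2-[3,5-dimethoxy-4-(3,4,5-trimethoxyphenoxy)phenoxy]-3,4,5-trimethoxyphenoxy}benzonitrile | N#Cc1c(OC)cc(OCc2ccccc2)cc1Oc1cc(OC)c(OC)c(OC)c1Oc1cc(OC)c(Oc2cc(OC)c(OC)c(OC)c2)c(OC)c1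
F5 | step 10 | 4-(3-{2-[3,5-dimethoxy-4-(3,4,5-trimethoxyphenoxy)phenoxy]-3,4,5-trimethoxyphenoxy}-4,5-dimethoxyphenoxy)-3,5-dimethoxybenzaldehyde | O=Cc1cc(OC)c(Oc2cc(OC)c(OC)c(Oc3cc(OC)c(OC)c(OC)c3Oc3cc(OC)c(Oc4cc(OC)c(OC)c(OC)c4)c(OC)c3)c2)c(OC)c1
F6 | step 10 | 4-(3-{2-[3,5-dimethoxy-4-(3,4,5-trimethoxyphenoxy)phenoxy]-3,4,5-trimethoxyphenoxy}-4,5-dimethoxyphenoxy)-3,5-dimethoxyphenyl formate | O=COc1cc(OC)c(Oc2cc(OC)c(OC)c(Oc3cc(OC)c(OC)c(OC)c3Oc3cc(OC)c(Oc4cc(OC)c(OC)c(OC)c4)c(OC)c3)c2)c(OC)c1
F7 | step 10 | 4-(3-{2-[3,5-dimethoxy-4-(3,4,5-trimethoxyphenoxy)phenoxy]-3,4,5-trimethoxyphenoxy}-4,5-dimethoxyphenoxy)-3,5-dimethoxyphenol | Oc1cc(OC)c(Oc2cc(OC)c(OC)c(Oc3cc(OC)c(OC)c(OC)c3Oc3cc(OC)c(Oc4cc(OC)c(OC)c(OC)c4)c(OC)c3)c2)c(OC)c1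
F8 | step 11 | tridecaacetate of 21 | CC(=O)Oc1cc(OC(C)=O)c(Oc2cc(OC(C)=O)c(OC(C)=O)c(Oc3cc(OC(C)=O)c(OC(C)=O)c(OC(C)=O)c3Oc3cc(OC(C)=O)c(Oc4cc(OC(C)=O)c(OC(C)=O)c(OC(C)=O)c4)c(OC(C)=O)c3)c2)c(OC(C)=O)c1
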